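**The measure.** If a flask of Q ends for want of D, the limiting reagent, I ask what each D leaves behind. Dividing the rate of gaining L by the rate of spending D removes time, so I used the end-of-run form: the yield per equivalent φ, final L over D charged, both per Q charged.

in all of them: Q 0.050 M

| flask | D | remark | time |
|---|---|---|---|
| north | 0.037 M | run made earlier |  |
| east | 0.23 M | run made earlier |  |
| Sunday's | 0.0250 M |  | 3.0 d |
| Friday's | 0.125 M |  | 3.0 d |
| Wednesday's | 0.200 M |  | 3.0 d |

| north: time / h | north: L / % | east: time / h | east: L / % |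
|---|---|---|---|
| 3.00 | 21.2 | 3.00 | 37.4 |
| 5.00 | 26.0 | 5.00 | 28.2 |
| 8.00 | 31.0 | 8.00 | 18.7 |
| 12.0 | 31.8 | 12.0 | 12.8 |
| 20.0 | 35.0 | 20.0 | 5.1 |
| 40.0 | 36.2 | 40.0 | 0 |

(readings scatter by 0.5 percentage points)

- final L, as a percentage of the Q charged, for each flask in turn (Sunday's, Friday's, Wednesday's)

- the numbers in the tables scatter by 0.5 percentage points (one standard deviation)

**Main step.** With Q + D → L by itself, one D gives one L. Sunday's flask then reaches 50.0%, and Friday's and Wednesday's reach 100%.

**Second addition.** The east run lost L, from 37.4% to 5.1%, so I added a second D to L. The north run held 36.2% at 40.0 h on 0.740 D per Q. I took that plateau for spent D, so I read φ = 0.489 from the north run. For Sunday's flask this gave 24.5%.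

**Excess D.** Friday's and Wednesday's flasks each hold more than 2 D per Q, so I let L decay in a pseudo-first-order tail. East's late slope, with 0.130 M of D assumed left, read 0.833 M⁻¹ h⁻¹. Starting from east's 37.4%, I reckoned 8.35% for Friday's flask and 0.0930% for Wednesday's.

**The forecast.** The forecast gave 30.5%, 4.5% and 0.1%, with “D runs out and L ≈ 30%” for Sunday's flask; its first figure stood above my Sunday's figure and its second below my Friday's.

**The result.** At 3.0 d, L stood at 27.4% in Sunday's flask, 6.53% in Friday's and 0.118% in Wednesday's.

    Q + D → L + J (k = 4.60 M⁻¹ h⁻¹)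
    D + L → E + J (k = 1.70 M⁻¹ h⁻¹)
    D + E ⇌ G + J (K = 1.80, k = 2.10 M⁻¹ h⁻¹)
    L ⇌ Z (K = 0.550, k = 0.500 h⁻¹)

**Sunday's ratio.** In Sunday's flask at 0.131 d, L was made 2.11 times as fast as it was used up, each step taken net, and by 3.00 d D stood at 0.033% of its charge. Sunday's φ came to 0.548, above the 0.489 read from the north run.

The data were computed for substances that don't exist.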